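## Retrosynthetic overview
1. 21 ⇐ 17: the acetic acid arm on C3 is carried as a vinyl group (anti-Markovnikov hydroboration–oxidation, then oxidation to CO2H). No C–C bond is made once the peroxide is in place.
2. Structural feature: in the 1,2-dioxolane ring, C3–C4–C5 is a CH2 flanked by two fully substituted carbons (C3: CH3 and the acid arm; C5: CH3 and the 2-methyl-10-phenyldecyl chain). Joining C3 to C5 turns this segment into a 1,1,2,2-tetrasubstituted cyclopropane, and the remaining ring atoms O1–O2 are molecular oxygen.
3. 17 ⇐ vinylcyclopropane 15 + O2 16: a thiyl-radical chain (3+2) oxygenation forms C5–O1 and C3–O2 and closes the dioxolane.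
4. 15 ⇐ dibromocarbene adduct 10 of the 1,1-disubstituted alkene 7 (Br → CH3; Br → CHO → CH=CH2). 7 ⇐ (S)-3-bromo-2-methylpropan-1-ol 2 (source of C2′) by two copper-catalysed couplings, with 7-phenylheptyl and isopropenyl Grignard reagents.
5. Ring order: the phenyl ring is bought, the cyclopropane is formed in step 4, and in step 8 the cyclopropane is opened and the 1,2-dioxolane closed.

Key step: step 8

Remark: cyclopropanes 10–15 are carried as mixtures of ring stereoisomers (their SMILES fix only the side-chain centre), because step 8 erases both ring centres. Compounds 1, 2 and 6 are taken as catalogue items. C3, C4, C5, O1, O2, C1′ and C2′ are the locants of the target.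

## Route

Step 1
Reactants: 1 (7-bromoheptyl)benzene (2.2 equiv); 2 (2S)-3-bromo-2-methylpropan-1-ol
Product: 4 (2R)-2-methyl-10-phenyldecan-1-ol, via (7-phenylheptyl)magnesium bromide 3 (not isolated)
Conditions: 1, Mg, THF, reflux; then 2, Li2CuCl4 (5 mol %), THF, −78 °C → rt; aq NH4Cl
Reagents that add atoms: none
Why: Copper-catalysed Kochi–Schlosser sp3–sp3 coupling of a primary alkyl Grignard reagent with a primary bromide, in which the first equivalent of 3 only turns the hydroxyl of 2 into an inert magnesium alkoxide; the purchased stereocentre is β to the reacting carbon and is carried over unchanged (S becomes R through CIP ranking only), which sets C2′ of the target.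

Step 2
Reactants: 4 (2R)-2-methyl-10-phenyldecan-1-ol
Product: 5 [(9R)-10-iodo-9-methyldecyl]benzene
Conditions: I2, PPh3, imidazole, CH2Cl2, 0 °C → rt
Reagents that add atoms: iodine, II
Why: Appel-type iodination displaces the oxyphosphonium ion by SN2 at the CH2 carbon, so the neighbouring stereocentre is not touched.

Step 3
Reactants: 5 [(9R)-10-iodo-9-methyldecyl]benzene; 6 isopropenylmagnesium bromide
Product: 7 [(9R)-9,11-dimethyldodec-11-en-1-yl]benzene
Conditions: 6 (3 equiv), CuI (0.3 equiv), THF, −30 °C → rt
Reagents that add atoms: isopropenylmagnesium bromide 6, CC(=C)[Mg]Br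
Why: Copper(I)-catalysed coupling of an alkenyl Grignard reagent with a β-branched primary iodide is a standard way to attach an isopropenyl group, and substitution at CH2 leaves C2′ intact.

Step 4
Reactants: 7 [(9R)-9,11-dimethyldodec-11-en-1-yl]benzene; 8 bromoform
Product: 10 1,1-dibromo-2-methyl-2-[(2R)-2-methyl-10-phenyldecyl]cyclopropane (both epimers at ring C2), via dibromocarbene 9 (not isolated)
Conditions: 8 (3 equiv), 50% aq NaOH, BnEt3NCl (5 mol %), CH2Cl2, 0 °C → rt, vigorous stirring
Reagents that add atoms: bromoform 8, BrC(Br)Br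
Why: Phase-transfer generation of dibromocarbene (Makosza conditions) and its concerted [2+1] addition to the electron-rich 1,1-dialkyl alkene, the only reactive π-system since the phenyl ring is inert; the new ring centre forms unselectively, which does not matter.

Step 5
Reactants: 10 1,1-dibromo-2-methyl-2-[(2R)-2-methyl-10-phenyldecyl]cyclopropane
Product: 12 1-bromo-1,2-dimethyl-2-[(2R)-2-methyl-10-phenyldecyl]cyclopropane (mixture of ring stereoisomers), via α-bromocyclopropyllithium carbenoid 11 (not isolated)
Conditions: n-BuLi (1.05 equiv), THF, −100 °C, 15 min; MeI (5 equiv), −100 → −30 °C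
Reagents that add atoms: iodomethane, CI
Why: Lithiation–alkylation of a gem-dibromocyclopropane, in which Br/Li exchange gives carbenoid 11 that lives long enough in THF below about −90 °C to be C-methylated by the small, reactive MeI before α-elimination; which bromine is exchanged is irrelevant because step 8 erases the ring centres.

Step 6
Reactants: 12 1-bromo-1,2-dimethyl-2-[(2R)-2-methyl-10-phenyldecyl]cyclopropane
Product: 14 1,2-dimethyl-2-[(2R)-2-methyl-10-phenyldecyl]cyclopropane-1-carbaldehyde (mixture of ring stereoisomers), via tertiary cyclopropyllithium 13 (not isolated)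
Conditions: t-BuLi (2.1 equiv), Et2O, −78 °C, 30 min; DMF (4 equiv), −78 → 0 °C; H2O
Reagents that add atoms: N,N-dimethylformamide, CN(C)C=O
Why: Irreversible Br/Li exchange with two equivalents of t-BuLi gives the stable tertiary cyclopropyllithium 13, and its Bouveault-type formylation with DMF stops at the aldehyde oxidation level until work-up; the remote phenyl and alkyl C–H bonds are not metalated at −78 °C.

Step 7
Reactants: 14 1,2-dimethyl-2-[(2R)-2-methyl-10-phenyldecyl]cyclopropane-1-carbaldehyde
Product: 15 1-ethenyl-1,2-dimethyl-2-[(2R)-2-methyl-10-phenyldecyl]cyclopropane (all ring stereoisomers)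
Conditions: MePPh3Br (1.5 equiv), KOt-Bu (1.4 equiv), THF, 0 °C; then 14, 0 °C → rt
Reagents that add atoms: methyltriphenylphosphonium bromide, C[P+](c1ccccc1)(c1ccccc1)c1ccccc1.[Br-]
Why: Wittig methylenation with the small unstabilised ylide is reliable even on a hindered aldehyde, and 14 cannot enolise because its α-carbon is quaternary.

Step 8
Reactants: 15 1-ethenyl-1,2-dimethyl-2-[(2R)-2-methyl-10-phenyldecyl]cyclopropane; 16 dioxygen
Product: 17 (3R,5R)-3-ethenyl-3,5-dimethyl-5-[(2R)-2-methyl-10-phenyldecyl]-1,2-dioxolane
Conditions: Ph2S2 (0.2 equiv), AIBN (0.1 equiv), O2 (1 atm), PhH–MeCN 1:1, 0–5 °C, hν (sunlamp, Pyrex); SiO2 chromatography, then preparative HPLC (polysaccharide chiral phase)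
Reagents that add atoms: dioxygen 16, O=O
Why: PhS•, released from Ph2S2 by light with AIBN as co-initiator, adds reversibly to the vinyl CH2 of 15, and the resulting cyclopropylcarbinyl radical breaks the bond between the two quaternary ring carbons to give a trisubstituted allyl sulfide and the tertiary radical at the future C5, which captures O2 (C5–O1). The tertiary peroxyl radical, which terminates slowly and has no good hydrogen donor at hand, closes the 1,2-dioxolane by 5-exo-trig attack of its outer oxygen on the methyl-bearing alkene carbon (C3–O2), and the β-sulfanyl radical then expels PhS•, which restores the vinyl group and carries the chain. The closest known reaction type is the thiyl- or selenyl-radical-catalysed oxygenation of vinylcyclopropanes to 3-vinyl-1,2-dioxolanes, used here on a ring that bears only alkyl groups and two quaternary carbons. Since C5 passes through a planar radical and C3 through an sp2 carbon, all ring stereoisomers of 15 feed the same intermediates. C3 is set relative to C5 in a chair-like transition state in which the branched chain on C5 lies pseudoequatorial and the smaller C5 methyl takes the 1,3-syn contact with the C3 methyl, so chain and vinyl (hence the two methyls) should end up cis, although the bias between CH3 and CH2R can only be modest and the trans pair is removed on silica; C5 itself is not controlled by the C2′ centre, so the (3S,5S,2′R) cis isomer forms as well and is removed by preparative HPLC. The step needs ring opening toward the tertiary and not the primary radical, secured by the gem-dialkyl ring carbon and the strain of the tetrasubstituted bond, and 5-exo rather than 6-endo closure, secured by the short O–O–C5–C4 tether and by the fast, practically irreversible loss of PhS• from the exo adduct.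

Step 9
Reactants: 17 (3R,5R)-3-ethenyl-3,5-dimethyl-5-[(2R)-2-methyl-10-phenyldecyl]-1,2-dioxolane
Product: 19 2-[(3S,5R)-3,5-dimethyl-5-[(2R)-2-methyl-10-phenyldecyl]-1,2-dioxolan-3-yl]ethan-1-ol, via B-alkyl-9-BBN adduct 18 (not isolated)
Conditions: 9-BBN (1.5 equiv), THF, 0 °C → rt; then 3 M NaOH, 30% H2O2, 0 °C
Reagents that add atoms: hydrogen peroxide, OO
Why: Anti-Markovnikov hydroboration–oxidation, in which the bulky 9-BBN places boron on the terminal carbon of a vinyl group attached to a quaternary carbon; a di-tert-alkyl peroxide without α-hydrogen should tolerate the borane and cold alkaline H2O2, as cyclic peroxides are known to do, and no stereocentre is touched (C3 changes from R to S through CIP ranking only).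

Step 10
Reactants: 19 2-[(3S,5R)-3,5-dimethyl-5-[(2R)-2-methyl-10-phenyldecyl]-1,2-dioxolan-3-yl]ethan-1-ol
Product: 21 2-[(3R,5R)-3,5-dimethyl-5-[(2R)-2-methyl-10-phenyldecyl]-1,2-dioxolan-3-yl]acetic acid, via dioxolanylacetaldehyde 20 (not isolated)
Conditions: TEMPO (0.2 equiv), PhI(OAc)2 (2.5 equiv), CH2Cl2–H2O 2:1, rt
Reagents that add atoms: water, O
Why: Oxoammonium (TEMPO/PhI(OAc)2) oxidation of the primary alcohol through aldehyde 20 and its hydrate to the acid is metal-free and weakly acidic, so the O–O bond is not reduced, the β-peroxy aldehyde does not undergo base-induced β-elimination, and the benzylic position and all three stereocentres stay untouched.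

## Compound list
1 | (7-bromoheptyl)benzene | BrCCCCCCCc1ccccc1 | starting material
2 | (2S)-3-bromo-2-methylpropan-1-ol | C[C@H](CBr)CO | starting material
3 | (7-phenylheptyl)magnesium bromide | Br[Mg]CCCCCCCc1ccccc1 | intermediate (not isolated)
4 | (2R)-2-methyl-10-phenyldecan-1-ol | C[C@H](CCCCCCCCc1ccccc1)CO | intermediate
5 | [(9R)-10-iodo-9-methyldecyl]benzene | C[C@H](CCCCCCCCc1ccccc1)CI | intermediate
6 | isopropenylmagnesium bromide (prop-1-en-2-ylmagnesium bromide) | CC(=C)[Mg]Br | starting material
7 | [(9R)-9,11-dimethyldodec-11-en-1-yl]benzene | C[C@H](CCCCCCCCc1ccccc1)CC(C)=C | intermediate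
8 | bromoform | BrC(Br)Br | starting material
9 | dibromocarbene | Br[C]Br | intermediate (not isolated)
10 | 1,1-dibromo-2-methyl-2-[(2R)-2-methyl-10-phenyldecyl]cyclopropane | C[C@H](CCCCCCCCc1ccccc1)CC1(C)CC1(Br)Br | intermediate
11 | 1-bromo-1-lithio-2-methyl-2-[(2R)-2-methyl-10-phenyldecyl]cyclopropane | C[C@H](CCCCCCCCc1ccccc1)CC1(C)CC1([Li])Br | intermediate (not isolated)
12 | 1-bromo-1,2-dimethyl-2-[(2R)-2-methyl-10-phenyldecyl]cyclopropane | C[C@H](CCCCCCCCc1ccccc1)CC1(C)CC1(C)Br | intermediate
13 | {1,2-dimethyl-2-[(2R)-2-methyl-10-phenyldecyl]cyclopropyl}lithium | C[C@H](CCCCCCCCc1ccccc1)CC1(C)CC1(C)[Li] | intermediate (not isolated)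
14 | 1,2-dimethyl-2-[(2R)-2-methyl-10-phenyldecyl]cyclopropane-1-carbaldehyde | C[C@H](CCCCCCCCc1ccccc1)CC1(C)CC1(C)C=O | intermediate
15 | 1-ethenyl-1,2-dimethyl-2-[(2R)-2-methyl-10-phenyldecyl]cyclopropane | C[C@H](CCCCCCCCc1ccccc1)CC1(C)CC1(C)C=C | intermediate
16 | dioxygen | O=O | starting material
17 | (3R,5R)-3-ethenyl-3,5-dimethyl-5-[(2R)-2-methyl-10-phenyldecyl]-1,2-dioxolane | C[C@H](CCCCCCCCc1ccccc1)C[C@]1(C)C[C@](C)(C=C)OO1 | intermediate
18 | 9-{2-[(3S,5R)-3,5-dimethyl-5-[(2R)-2-methyl-10-phenyldecyl]-1,2-dioxolan-3-yl]ethyl}-9-borabicyclo[3.3.1]nonane | C[C@H](CCCCCCCCc1ccccc1)C[C@]1(C)C[C@](C)(CCB2C3CCCC2CCC3)OO1 | intermediate (not isolated)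
19 | 2-[(3S,5R)-3,5-dimethyl-5-[(2R)-2-methyl-10-phenyldecyl]-1,2-dioxolan-3-yl]ethan-1-ol | C[C@H](CCCCCCCCc1ccccc1)C[C@]1(C)C[C@](C)(CCO)OO1 | intermediate
20 | 2-[(3R,5R)-3,5-dimethyl-5-[(2R)-2-methyl-10-phenyldecyl]-1,2-dioxolan-3-yl]acetaldehyde | C[C@H](CCCCCCCCc1ccccc1)C[C@]1(C)C[C@](C)(CC=O)OO1 | intermediate (not isolated)
21 | 2-[(3R,5R)-3,5-dimethyl-5-[(2R)-2-methyl-10-phenyldecyl]-1,2-dioxolan-3-yl]acetic acid | C[C@H](CCCCCCCCc1ccccc1)C[C@]1(C)C[C@](C)(CC(=O)O)OO1 | target

## Step count and risks
Total step count: 10. Longest linear sequence: 10 (from 1 or 2 to 21).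

**Step 8.**
- What may go wrong: the chain may break down because closure of the tertiary peroxyl radical onto a fully substituted alkene carbon is slow. 6-endo closure, hydrogen abstraction or a second oxygenation could then compete.
- The cis/trans bias may also be weak, and the ring isomers may resolve poorly.
- Fallback: O2 capture is moved to a cyclopropanol, and the acetate arm is added afterwards by peroxycarbenium chemistry, all of it known chemistry. The detour sets out from bromide 12. Exchange with t-BuLi to 13 and quenching with B(OMe)3 give dimethyl cyclopropylboronate F1, and H2O2/NaOH gives tertiary cyclopropanol F2. Mn(acac)2-catalysed autoxidation (O2, benzene, rt) opens the ring toward the same tertiary C5 radical; after O2 capture the chain closes on the carbonyl carbon to 1,2-dioxolan-3-ol F3. MeOH with catalytic TsOH gives 3-methoxy-1,2-dioxolane F4. TiCl4 (CH2Cl2, −78 °C) ionises it, and the tert-butyldimethylsilyl ketene acetal of methyl acetate adds to give methyl dioxolanylacetate F5, whose isomers are separated by HPLC. LiOH in THF–H2O comes back to the route at 21.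

**Step 9.**
- What may go wrong: the B–H reagent may reductively cleave the O–O bond, or the neighbouring trialkylborane may cleave it by boron-to-oxygen migration.
- Hydroboration of the hindered, oxygen-deactivated vinyl group may also be sluggish.
- Fallback: boron is avoided. From 17, a nitrite-modified aldehyde-selective Wacker oxidation (PdCl2(PhCN)2, CuCl2, AgNO2, t-BuOH–MeNO2, O2, rt) gives aldehyde 20, now isolated; the quaternary, oxygen-bearing allylic carbon directs oxygen to the terminal carbon. Pinnick oxidation (NaClO2, NaH2PO4, 2-methylbut-2-ene, t-BuOH–H2O) comes back to the route at 21 (no new compound: F0).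

**Step 5.**
- What may go wrong: the carbenoid may undergo premature α-elimination, followed by ring opening to an allene or C–H insertion.
- Butylation or protonation may compete with methylation.
- Fallback: the ring is built from the other side, with C4 as the carbene carbon and both methyl groups already on the alkene, so no α-halo carbenoid is needed. The detour sets out from alkene 7. Ozonolysis (O3, CH2Cl2, −78 °C; Me2S) gives methyl ketone F6. A Horner–Wadsworth–Emmons reaction with triethyl 2-phosphonopropionate (NaH, THF, reflux) gives tetrasubstituted enoate F7 as an E/Z mixture, which is harmless here. DIBAL-H gives allylic alcohol F8. Hydroxyl-directed Furukawa–Simmons–Smith cyclopropanation (Et2Zn, CH2I2, CH2Cl2) gives cyclopropylmethanol F9, and Dess–Martin oxidation comes back to the route at aldehyde 14.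

## Further compounds
F1 | step 8 | dimethyl {1,2-dimethyl-2-[(2R)-2-methyl-10-phenyldecyl]cyclopropyl}boronate | C[C@H](CCCCCCCCc1ccccc1)CC1(C)CC1(C)B(OC)OC
F2 | step 8 | 1,2-dimethyl-2-[(2R)-2-methyl-10-phenyldecyl]cyclopropan-1-ol | C[C@H](CCCCCCCCc1ccccc1)CC1(C)CC1(C)O
F3 | step 8 | 3,5-dimethyl-5-[(2R)-2-methyl-10-phenyldecyl]-1,2-dioxolan-3-ol | C[C@H](CCCCCCCCc1ccccc1)CC1(C)CC(C)(O)OO1
F4 | step 8 | 3-methoxy-3,5-dimethyl-5-[(2R)-2-methyl-10-phenyldecyl]-1,2-dioxolane | C[C@H](CCCCCCCCc1ccccc1)CC1(C)CC(C)(OC)OO1
F5 | step 8 | methyl 2-[(3R,5R)-3,5-dimethyl-5-[(2R)-2-methyl-10-phenyldecyl]-1,2-dioxolan-3-yl]acetate | C[C@H](CCCCCCCCc1ccccc1)C[C@]1(C)C[C@](C)(CC(=O)OC)OO1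
F0 | step 9 | none | none
F6 | step 5 | (4R)-4-methyl-12-phenyldodecan-2-one | C[C@H](CCCCCCCCc1ccccc1)CC(C)=O
F7 | step 5 | ethyl (5R)-2,3,5-trimethyl-13-phenyltridec-2-enoate (E/Z mixture) | C[C@H](CCCCCCCCc1ccccc1)CC(C)=C(C)C(=O)OCC
F8 | step 5 | (5R)-2,3,5-trimethyl-13-phenyltridec-2-en-1-ol (E/Z mixture) | C[C@H](CCCCCCCCc1ccccc1)CC(C)=C(C)CO
F9 | step 5 | {1,2-dimethyl-2-[(2R)-2-methyl-10-phenyldecyl]cyclopropyl}methanol | C[C@H](CCCCCCCCc1ccccc1)CC1(C)CC1(C)CO
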